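Readings and results stem from a simulated flask for an exercise, noise included.

The easy step is the end point, so I start from the earlier runs.

| flask | starting material | free catalyst | remark | time |
|---|---|---|---|---|
| dawn | 0.10 M | 2 mol% | run made earlier |  |
| winter | 0.40 M | 2 mol% | run made earlier |  |
| noon | 0.20 M | 1 mol% | run made earlier |  |
| flask | 0.20 M | 2 mol% |  | 2.5 min |

| run | time / s | target / % | starting material / % | side product / % | catalyst intermediate / % |
|---|---|---|---|---|---|
| dawn | 10.0 | 30 | 41 | 24 | 3 |
| dawn | 12.0 | 36 | 35 | 31 | 0 |
| dawn | 20.0 | 49 | 8 | 43 | 2 |
| dawn | 30.0 | 51 | 0 | 49 | 0 |
| dawn | 50.0 | 55 | 0 | 51 | 0 |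
| dawn | 90.0 | 53 | 1 | 49 | 0 |
| winter | 10.0 | 26 | 17 | 56 | 3 |
| winter | 20.0 | 34 | 0 | 63 | 2 |
| winter | 30.0 | 32 | 3 | 64 | 2 |
| winter | 50.0 | 36 | 2 | 66 | 0 |
| winter | 60.0 | 35 | 3 | 62 | 0 |
| winter | 90.0 | 35 | 0 | 63 | 0 |
| noon | 10.0 | 12 | 60 | 26 | 1 |
| noon | 15.0 | 15 | 38 | 44 | 0 |
| noon | 25.0 | 27 | 7 | 65 | 4 |
| noon | 50.0 | 29 | 4 | 70 | 0 |
| noon | 90.0 | 31 | 1 | 68 | 0 |

(standard deviation of a reading: 2 percentage points)

- a species is counted by the starting material in it: one side product counts as two

- the species that holds most of what was charged as starting material, at 2.5 min (side product / target / starting material / catalyst intermediate)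
- the largest share itself, whichever of these holds it, in percent of the starting material charged

1. End state. By 50.0 s the starting material reads at most 4 % in dawn, winter and noon, and 2.5 min lies beyond the last reading at 90.0 s. So I treat this flask as finished: the question is how target and side product split the charge.

2. Main step. Taken by itself, it turns the whole charge into target. Early on I take the catalyst as held as catalyst intermediate (the resting state), since dawn reads 3 % at 10.0 s on a loading of 2 mol%. The fraction of the charge converted per second then goes with the loading.

3. Side step. Starting material meets target, which moves the number towards side product. With a the fraction left and p the fraction as target, its speed in fractions goes with concentration times a times p. So at a fixed loading I expect more side product from a higher concentration, and dawn and winter, both at 2 mol%, show it: their last readings give 49 % and 63 % side product. From these two readings I take the doubling step, the points of side share gained per doubling of the concentration at a fixed loading of 2 mol%: 7 percentage points.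

4. The rest. The catalyst intermediate reads 0 %, 0 % and 0 % at the last readings of dawn, winter and noon, so I leave it out of the end number.

5. Reckoning. This flask has dawn's loading and twice dawn's concentration, so it stands one doubling above dawn. I add the doubling step to dawn's last reading and get side product 56.0 %, which leaves target 44.0 %.

The forecast says side product at 57 %, holding that “side formation has a higher order in starting material”.

The flask gives side product at 55.9 %, and it still holds 55.9 % at 25.0 min. This flask stands 6.9 points above dawn's last reading, against a doubling step of 7 points.

    starting material + free catalyst → catalyst intermediate (k = 94.0 /M/s)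
    catalyst intermediate → free catalyst + target (k = 3.30 /s)
    starting material + target → side product (k = 1.10 /M/s)

Now take the same flask with 0.34 M of starting material, at the same loading. That neighbour stands 0.766 doublings above this flask, so the doubling step of 7 points gives 61.2 % side product. The computed result is 62.6 %.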